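**Retrosynthetic overview**
- Target 18 ← removal of three aryl TBS groups from the (2S)-flavanone 17.
- 17 ← one flask: ring A by [4+2] cycloaddition/aromatisation of a 1-methoxy-1,3-bis(silyloxy)diene 14 with the terminal enynone 7, then ring C by catalyst-controlled oxa-Michael closure of the 2'-hydroxychalcone formed in situ (sets C2).
- Diene 14 ← methyl acetoacetate + 2 prenyl bromide (γ, then α), then two enol silylations (TBS on the future 7-O, TMS on the future O1).
- Enynone 7 ← 2,4-dihydroxybenzaldehyde: silylation, Horner–Wadsworth–Emmons to the Weinreb enamide, ethynyl Grignard.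
- Ring order: B is bought; A forms first and C second, both in step 5.

Assumption: the target is read from the SMILES as the (2S)-flavanone. The quinidine-derived thiourea is taken to give 2S in step 5; this must be confirmed on the first run (chiral HPLC, CD), and the quinine-derived pseudo-enantiomer is used instead if the sense is opposite.

**Step 1**
Reactants: 1 2,4-dihydroxybenzaldehyde; 2 tert-butyldimethylsilyl chloride
Product: 3 2,4-bis[(tert-butyldimethylsilyl)oxy]benzaldehyde
Conditions: TBSCl (2.4 equiv), imidazole (5 equiv), DMF, 0 °C → rt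
Reagents that add atoms: tert-butyldimethylsilyl chloride (2), CC(C)(C)[Si](C)(C)Cl
Why: Imidazole-promoted O-silylation (Corey TBS protection) of both phenols; the aryl TBS ethers survive the later base, Grignard and thermal steps and are cleaved by fluoride at the end.

**Step 2**
Reactants: 3 2,4-bis[(tert-butyldimethylsilyl)oxy]benzaldehyde; 4 diethyl {2-[methoxy(methyl)amino]-2-oxoethyl}phosphonate; 5 ethynylmagnesium bromide
Product: 7 (1E)-1-{2,4-bis[(tert-butyldimethylsilyl)oxy]phenyl}pent-1-en-4-yn-3-one, via Weinreb enamide 6 (not isolated)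
Conditions: NaH, 4, THF, 0 °C → rt; then HC≡CMgBr (2.5 equiv), 0 °C; inverse quench into cold 1 M HCl
Reagents that add atoms: diethyl {2-[methoxy(methyl)amino]-2-oxoethyl}phosphonate (4), CCOP(=O)(CC(=O)N(C)OC)OCC; ethynylmagnesium bromide (5), C#C[Mg]Br
Why: Horner–Wadsworth–Emmons olefination with the stabilised phosphonate gives the E-enamide, and the Weinreb ketone synthesis stops at the ynone through the stable magnesium chelate; the acidic inverse quench keeps the released MeONHMe from adding to the ynone.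

**Step 3**
Reactants: 8 methyl acetoacetate; 9 prenyl bromide (2.1 equiv in two portions)
Product: 11 methyl 7-methyl-2-(3-methylbut-2-en-1-yl)-3-oxooct-6-enoate, via γ-prenylated keto ester enolate 10 (not isolated)
Conditions: NaH, THF, 0 °C; n-BuLi, 0 °C; 9 (1.0 equiv), 0 °C; then 9 (1.1 equiv), DMPU, rt → 45 °C
Reagents that add atoms: prenyl bromide (9), CC(C)=CCBr
Why: Weiler dianion alkylation puts the first prenyl group on the more nucleophilic γ-carbon, and the β-keto ester mono-enolate that remains is then C-alkylated at the α-carbon by the second portion of the allylic bromide.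

**Step 4**
Reactants: 11 methyl 7-methyl-2-(3-methylbut-2-en-1-yl)-3-oxooct-6-enoate; 2 tert-butyldimethylsilyl chloride; 12 trimethylsilyl chloride
Product: 14 (3Z)-3-[(tert-butyldimethylsilyl)oxy]-1-methoxy-7-methyl-2-(3-methylbut-2-en-1-yl)-1-[(trimethylsilyl)oxy]octa-1,3,6-triene, via TBS enol ether 13 (not isolated)
Conditions: NaH, THF, 0 °C; TBSCl, rt; then LDA, −78 °C; TMSCl, −78 → 0 °C; evaporate, pentane, filter under Ar, use crude
Reagents that add atoms: tert-butyldimethylsilyl chloride (2), CC(C)(C)[Si](C)(C)Cl; trimethylsilyl chloride (12), C[Si](C)(C)Cl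
Why: O-silylation of the keto ester enolate followed by kinetic γ-deprotonation and O-trapping is the standard route to Chan-type 1-methoxy-1,3-bis(silyloxy)dienes; A(1,3) strain with the C2 prenyl group places the C4 substituent cis to OTBS (3Z, the s-cis-competent geometry), and the two different silyl groups differentiate the two future phenol oxygens.

**Step 5**
Reactants: 7 (1E)-1-{2,4-bis[(tert-butyldimethylsilyl)oxy]phenyl}pent-1-en-4-yn-3-one; 14 mixed bis-silyl diene (1.3 equiv)
Product: 17 (2S)-2-{2,4-bis[(tert-butyldimethylsilyl)oxy]phenyl}-7-[(tert-butyldimethylsilyl)oxy]-6,8-bis(3-methylbut-2-en-1-yl)-2,3-dihydro-4H-chromen-4-one, via cyclohexadiene cycloadduct 15 (not isolated), via 2'-hydroxychalcone 16 (not isolated)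
Conditions: PhMe, −20 → 50 °C; MeOH (3 equiv), 40 °C, then evaporate; 1-[3,5-bis(trifluoromethyl)phenyl]-3-[(9R)-6'-methoxycinchonan-9-yl]thiourea (quinidine-derived, 15 mol %), PhMe, 0 °C → rt
Reagents that add atoms: none
Why: Proposed new method: the nucleophilic C4 terminus of the diene attacks the unsubstituted alkyne carbon of the ynone and the ketene-acetal carbon closes on the acyl-bearing carbon (normal-demand [4+2]; the terminal ynone is far more reactive than the electron-rich cinnamoyl alkene); loss of MeOSiMe3 and tautomerisation aromatise ring A to chalcone 16, in which only the 2'-OH is free; the bifunctional thiourea then ion-pairs this phenol through its quinuclidine and hydrogen-bonds the enone carbonyl, so that 6-endo oxa-Michael addition closes ring C and sets C2 as S. The closest known reaction types are the Diels–Alder/aromatisation of Chan/Brassard dienes with alkynyl ketones to 2,4-dioxygenated aryl ketones and the cinchona-thiourea-catalysed intramolecular oxa-Michael closure of 2'-hydroxyaryl enones to flavanones.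

**Step 6**
Reactants: 17 (2S)-tris-TBS flavanone
Product: 18 (2S)-2-(2,4-dihydroxyphenyl)-7-hydroxy-6,8-bis(3-methylbut-2-en-1-yl)-2,3-dihydro-4H-chromen-4-one
Conditions: HF·pyridine, pyridine, THF, 0 °C → rt
Reagents that add atoms: none
Why: Fluoride-driven desilylation of the three aryl silyl ethers in a weakly acidic buffered medium, which avoids phenoxide-induced retro-oxa-Michael opening (racemisation at C2) and is too mild to cyclise the ortho-prenyl phenol to a chroman; C2 is not touched.

**Compound list**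
1 | 2,4-dihydroxybenzaldehyde | O=Cc1ccc(O)cc1O | starting material
2 | tert-butyldimethylsilyl chloride | CC(C)(C)[Si](C)(C)Cl | starting material
3 | 2,4-bis[(tert-butyldimethylsilyl)oxy]benzaldehyde | O=Cc1ccc(O[Si](C)(C)C(C)(C)C)cc1O[Si](C)(C)C(C)(C)C | intermediate
4 | diethyl {2-[methoxy(methyl)amino]-2-oxoethyl}phosphonate | CCOP(=O)(CC(=O)N(C)OC)OCC | starting material
5 | ethynylmagnesium bromide | C#C[Mg]Br | starting material
6 | (2E)-3-{2,4-bis[(tert-butyldimethylsilyl)oxy]phenyl}-N-methoxy-N-methylprop-2-enamide | CON(C)C(=O)/C=C/c1ccc(O[Si](C)(C)C(C)(C)C)cc1O[Si](C)(C)C(C)(C)C | intermediate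
7 | (1E)-1-{2,4-bis[(tert-butyldimethylsilyl)oxy]phenyl}pent-1-en-4-yn-3-one | C#CC(=O)/C=C/c1ccc(O[Si](C)(C)C(C)(C)C)cc1O[Si](C)(C)C(C)(C)C | intermediate
8 | methyl acetoacetate | COC(=O)CC(C)=O | starting material
9 | prenyl bromide (1-bromo-3-methylbut-2-ene) | CC(C)=CCBr | starting material
10 | methyl 7-methyl-3-oxooct-6-enoate (present as its Na/Li enolate) | COC(=O)CC(=O)CCC=C(C)C | intermediate
11 | methyl 7-methyl-2-(3-methylbut-2-en-1-yl)-3-oxooct-6-enoate (racemic) | COC(=O)C(CC=C(C)C)C(=O)CCC=C(C)C | intermediate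
12 | trimethylsilyl chloride | C[Si](C)(C)Cl | starting material
13 | methyl 3-[(tert-butyldimethylsilyl)oxy]-7-methyl-2-(3-methylbut-2-en-1-yl)octa-2,6-dienoate (E/Z mixture) | COC(=O)C(CC=C(C)C)=C(CCC=C(C)C)O[Si](C)(C)C(C)(C)C | intermediate
14 | (3Z)-3-[(tert-butyldimethylsilyl)oxy]-1-methoxy-7-methyl-2-(3-methylbut-2-en-1-yl)-1-[(trimethylsilyl)oxy]octa-1,3,6-triene (C1=C2 geometry not defined) | COC(O[Si](C)(C)C)=C(CC=C(C)C)/C(O[Si](C)(C)C(C)(C)C)=C/CC=C(C)C | intermediate
15 | (2E)-3-{2,4-bis[(tert-butyldimethylsilyl)oxy]phenyl}-1-{4-[(tert-butyldimethylsilyl)oxy]-6-methoxy-3,5-bis(3-methylbut-2-en-1-yl)-6-[(trimethylsilyl)oxy]cyclohexa-1,4-dien-1-yl}prop-2-en-1-one (diastereomer mixture) | COC1(O[Si](C)(C)C)C(C(=O)/C=C/c2ccc(O[Si](C)(C)C(C)(C)C)cc2O[Si](C)(C)C(C)(C)C)=CC(CC=C(C)C)C(O[Si](C)(C)C(C)(C)C)=C1CC=C(C)C | intermediate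
16 | (2E)-3-{2,4-bis[(tert-butyldimethylsilyl)oxy]phenyl}-1-{4-[(tert-butyldimethylsilyl)oxy]-2-hydroxy-3,5-bis(3-methylbut-2-en-1-yl)phenyl}prop-2-en-1-one | CC(C)=CCc1cc(C(=O)/C=C/c2ccc(O[Si](C)(C)C(C)(C)C)cc2O[Si](C)(C)C(C)(C)C)c(O)c(CC=C(C)C)c1O[Si](C)(C)C(C)(C)C | intermediate
17 | (2S)-2-{2,4-bis[(tert-butyldimethylsilyl)oxy]phenyl}-7-[(tert-butyldimethylsilyl)oxy]-6,8-bis(3-methylbut-2-en-1-yl)-2,3-dihydro-4H-chromen-4-one | CC(C)=CCc1cc2c(c(CC=C(C)C)c1O[Si](C)(C)C(C)(C)C)O[C@H](c1ccc(O[Si](C)(C)C(C)(C)C)cc1O[Si](C)(C)C(C)(C)C)CC2=O | intermediate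
18 | (2S)-2-(2,4-dihydroxyphenyl)-7-hydroxy-6,8-bis(3-methylbut-2-en-1-yl)-2,3-dihydro-4H-chromen-4-one | CC(C)=CCc1cc2c(c(CC=C(C)C)c1O)O[C@H](c1ccc(O)cc1O)CC2=O | target

**Totals**
Total steps: 6. Longest linear sequence: 4 steps (1 → 2 → 5 → 6, or 3 → 4 → 5 → 6).

**Steps most likely to fail, with fallbacks**

Step 5. The direct chalcone closure may give low ee or stall (hindered 3'-prenyl group, electron-rich ortho-substituted β-aryl group, reversible addition). The fallback replaces asymmetric catalysis by a resolution. It sets out from chalcone 16, isolated by stopping step 5 after the methanol stage and filtering through silica. Compound 16 is closed without stereocontrol (DABCO or DBU 10 mol %, dry PhMe, 40 °C) to the racemic tris-TBS flavanone F1. F1 is then resolved kinetically by asymmetric transfer hydrogenation (RuCl[(R,R)-TsDPEN](p-cymene) 1 mol %, HCO2H/Et3N 5:2, EtOAc, rt, stopped near 52 % conversion). The catalyst hand is chosen so that the 2R ketone is the fast-reacting one, (R,R) being expected from the aryl ketone rule. The 2R enantiomer is reduced to the (2R,4R)-cis-flavan-4-ol F2, which is separated by chromatography, and the unreacted 2S ketone is compound 17, where the route is rejoined. If the cycloaddition half of step 5 is the problem, the fallback for step 4 supplies 16 without it.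

Step 4. The tetrasubstituted mixed bis-silyl diene may not form cleanly or may be too hindered or labile to use. The fallback gives up the de novo ring A and sets out from prenyl bromide 9 and aldehyde 3. Purchased 2',4'-dihydroxyacetophenone (CC(=O)c1ccc(O)cc1O) is C-prenylated twice with 9 (aq. KOH, 0 °C → rt; low-yielding, chromatographic separation from mono- and O-prenylated products) to give 1-[2,4-dihydroxy-3,5-bis(3-methylbut-2-en-1-yl)phenyl]ethanone F3. The non-chelated 4-OH is silylated with 2 (imidazole, DMF) to give the 4-O-TBS ketone F4. The dianion of F4 (LiHMDS 2.2 equiv, THF, −78 °C) is added to 3 to give the aldol adduct F5, and mild acid dehydration (PPTS, PhMe, 50 °C) gives chalcone 16. The route is rejoined at 16, which then goes through the catalyst stage of step 5.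

Step 3. The one-pot double prenylation may give α,α-dialkylated or O-alkylated material that is hard to separate. The fallback builds the same carbon skeleton by a Claisen condensation instead of alkylating an acetoacetate, and sets out from prenyl bromide 9. The lithium enolate of purchased methyl acetate (COC(C)=O; LDA, THF, −78 °C) is alkylated with 9 to give methyl 5-methylhex-4-enoate F6. Claisen self-condensation of F6 (NaH, cat. MeOH, THF, reflux, or TiCl4/Bu3N, CH2Cl2) gives keto ester 11 directly, since 11 is exactly the Claisen dimer of F6. The route is rejoined at 11.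

**Further compounds**
F1 | step 5 | racemic 2-{2,4-bis[(tert-butyldimethylsilyl)oxy]phenyl}-7-[(tert-butyldimethylsilyl)oxy]-6,8-bis(3-methylbut-2-en-1-yl)-2,3-dihydro-4H-chromen-4-one | CC(C)=CCc1cc2c(c(CC=C(C)C)c1O[Si](C)(C)C(C)(C)C)OC(c1ccc(O[Si](C)(C)C(C)(C)C)cc1O[Si](C)(C)C(C)(C)C)CC2=O
F2 | step 5 | (2R,4R)-2-{2,4-bis[(tert-butyldimethylsilyl)oxy]phenyl}-7-[(tert-butyldimethylsilyl)oxy]-6,8-bis(3-methylbut-2-en-1-yl)-3,4-dihydro-2H-chromen-4-ol | CC(C)=CCc1cc2c(c(CC=C(C)C)c1O[Si](C)(C)C(C)(C)C)O[C@@H](c1ccc(O[Si](C)(C)C(C)(C)C)cc1O[Si](C)(C)C(C)(C)C)C[C@H]2O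
F3 | step 4 | 1-[2,4-dihydroxy-3,5-bis(3-methylbut-2-en-1-yl)phenyl]ethanone | CC(=O)c1cc(CC=C(C)C)c(O)c(CC=C(C)C)c1O
F4 | step 4 | 1-{4-[(tert-butyldimethylsilyl)oxy]-2-hydroxy-3,5-bis(3-methylbut-2-en-1-yl)phenyl}ethanone | CC(=O)c1cc(CC=C(C)C)c(O[Si](C)(C)C(C)(C)C)c(CC=C(C)C)c1O
F5 | step 4 | 3-{2,4-bis[(tert-butyldimethylsilyl)oxy]phenyl}-1-{4-[(tert-butyldimethylsilyl)oxy]-2-hydroxy-3,5-bis(3-methylbut-2-en-1-yl)phenyl}-3-hydroxypropan-1-one (racemic) | CC(C)=CCc1cc(C(=O)CC(O)c2ccc(O[Si](C)(C)C(C)(C)C)cc2O[Si](C)(C)C(C)(C)C)c(O)c(CC=C(C)C)c1O[Si](C)(C)C(C)(C)C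
F6 | step 3 | methyl 5-methylhex-4-enoate | COC(=O)CCC=C(C)C
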